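**Retrosynthetic overview**
1. Both rings are closed last, in the biosynthetic order: first the 26-membered lactone by acyl transfer of C1 onto the C25 hydroxyl of seco acid 52, then the epoxide by oxygen transfer to the C30=C31 alkene of the finished macrolide, steered by the homoallylic C33 hydroxyl (the allylic C29 hydroxyl would give the wrong, erythro epoxide and is kept silylated).
2. The seco chain comes from two one-pot hydrozirconation/Negishi diene couplings (C19–C20, then C9–C10) between methyl alkynes and (E)-vinyl iodides.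
3. C20–C36 is made by a Roush double allylboration that joins aldehyde 31 and enal 37 through a C26–C28 linchpin and sets C25, C29 and the E C26=C27 alkene.
4. One Brown (Z)-γ-methoxyallylboration product (12) serves twice (C4–C9 and C14–C19), the same reaction on butanal gives C32/C33, and one mesylate (3) serves twice (C12 via allenylindium, C22 via allenylstannane).

Assumption: carbons are numbered C1 (lactone C=O) along the chain to C36 (propyl CH3), with C25 carrying the ring oxygen; the given SMILES defines the absolute configuration.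

**Route**

Step 1
Reactants: 1 pent-3-yn-2-one
Product: 2 (R)-pent-3-yn-2-ol
Conditions: RuCl[(R,R)-TsDPEN](p-cymene) (0.5 mol%), KOH (1 mol%), i-PrOH, rt
Reagents that add atoms: none
Why: Noyori asymmetric transfer hydrogenation of an alkynyl ketone, in which the (R,R)-diamine ruthenium hydride gives the (R)-carbinol in high ee.

Step 2
Reactants: 2 (R)-pent-3-yn-2-ol
Product: 3 (R)-pent-3-yn-2-yl methanesulfonate
Conditions: MsCl, Et3N, CH2Cl2, −78 → −20 °C
Reagents that add atoms: methanesulfonyl chloride CS(=O)(=O)Cl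
Why: O-sulfonylation with retention at carbon gives the propargylic leaving group used in both SN2′ reactions.

Step 3
Reactants: 3 (R)-pent-3-yn-2-yl methanesulfonate
Product: 4 (P)-tributyl(penta-2,3-dien-2-yl)stannane
Conditions: Bu3SnH, LiN(i-Pr)2, THF, 0 °C; CuBr·SMe2, −78 °C; then 3, −78 °C
Reagents that add atoms: tributyltin hydride CCCC[SnH](CCCC)CCCC
Why: Marshall anti-SN2′ displacement of the propargylic mesylate by a stannylcopper reagent turns the (R) centre into (P) axial chirality.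

Step 4
Reactants: 3 (R)-pent-3-yn-2-yl methanesulfonate; 5 formaldehyde
Product: 7 (S)-2-methylpent-3-yn-1-ol, via allenylindium species 6 (not isolated)
Conditions: Pd(dppf)Cl2 (5 mol%), InI (1.5 equiv), HCHO (monomer in THF, 3 equiv), THF/HMPA 3:1, rt
Reagents that add atoms: none
Why: Proposed new method: the closest known reaction is Marshall's palladium-catalysed conversion of propargylic mesylates into transient chiral allenylindium reagents (anti-SN2′ oxidative addition by zerovalent palladium, transmetalation with retention) that add to aldehydes by a cyclic syn-SE2′ path; formaldehyde has not been used as the aldehyde but is the least hindered electrophile possible, and the net anti/syn course places the CH2OH carbon opposite the departed mesylate, giving the (S) centre that becomes C12.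

Step 5
Reactants: 7 (S)-2-methylpent-3-yn-1-ol
Product: 8 (S)-1-bromo-2-methylpent-3-yne
Conditions: CBr4, PPh3, CH2Cl2, 0 °C
Reagents that add atoms: carbon tetrabromide BrC(Br)(Br)Br
Why: Appel bromination of a primary alcohol, which does not touch the stereocentre.

Step 6
Reactants: 9 allyl methyl ether; 10 3-(trimethylsilyl)prop-2-ynal
Product: 12 (3R,4R)-4-methoxy-1-(trimethylsilyl)hex-5-en-1-yn-3-ol, via (Z)-γ-methoxyallyl-B(dIpc)2 11 (not isolated)
Conditions: 9, s-BuLi, THF, −78 °C; (−)-Ipc2BOMe; BF3·OEt2; 10, −78 °C, 3 h; HOCH2CH2NH2, rt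
Reagents that add atoms: none
Why: Brown (Z)-γ-methoxyallylboration through a closed chair transition state gives the syn methoxy alcohol, and the Ipc groups from (+)-α-pinene direct attack to the Si face of the ynal, setting both centres (later C6/C7 and C16/C17).

Step 7
Reactants: 12 (3R,4R)-4-methoxy-1-(trimethylsilyl)hex-5-en-1-yn-3-ol
Product: 13 tert-butyl{[(3R,4R)-4-methoxy-1-(trimethylsilyl)hex-5-en-1-yn-3-yl]oxy}dimethylsilane
Conditions: TBSOTf, 2,6-lutidine, CH2Cl2, −78 °C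
Reagents that add atoms: tert-butyldimethylsilyl triflate CC(C)(C)[Si](C)(C)OS(=O)(=O)C(F)(F)F
Why: Silylation of the secondary propargylic alcohol (silyl ether protection).

Step 8
Reactants: 13 bis-silyl enyne
Product: 14 tert-butyl{[(3R,4R)-4-methoxyhex-5-en-1-yn-3-yl]oxy}dimethylsilane
Conditions: K2CO3 (0.2 equiv), MeOH, 0 °C → rt
Reagents that add atoms: none
Why: Base-catalysed methanolysis of the C(sp)–Si bond (protiodesilylation) leaves the O-silyl ether intact.

Step 9
Reactants: 14 terminal alkyne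
Product: 16 tert-butyl{[(1E,3R,4R)-1-iodo-4-methoxyhexa-1,5-dien-3-yl]oxy}dimethylsilane, via alkenylzirconocene chloride 15 (not isolated)
Conditions: Cp2Zr(H)Cl (1.05 equiv), CH2Cl2, 0 °C; I2, 0 °C
Reagents that add atoms: iodine II
Why: Hydrozirconation–iodination, in which syn addition of Zr–H to the terminal alkyne (faster than to the alkene) places Zr at the terminus and iodinolysis with retention gives the (E)-vinyl iodide.

Step 10
Reactants: 16 vinyl iodide; 17 methyl (2E,4E)-hexa-2,4-dienoate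
Product: 18 methyl (2E,4E,6R,7R,8E)-7-[(tert-butyldimethylsilyl)oxy]-9-iodo-6-methoxynona-2,4,8-trienoate (fragment A)
Conditions: second-generation Hoveyda–Grubbs catalyst RuCl2(H2IMes)(=CH-C6H4-2-Oi-Pr) (10 mol%), 17 (5 equiv), CH2Cl2, 40 °C
Reagents that add atoms: none
Why: Olefin cross-metathesis of the terminal alkene with the γ,δ-olefin of the sorbate (propene is lost) gives the conjugated (2E,4E)-dienoate under thermodynamic control, the electron-poor iodoalkene staying inert.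

Step 11
Reactants: 13 bis-silyl enyne; 8 (S)-1-bromo-2-methylpent-3-yne
Product: 20 tert-butyl{[(3R,4R,8R)-4-methoxy-8-methyl-1-(trimethylsilyl)undeca-1,9-diyn-3-yl]oxy}dimethylsilane, via B-alkyl-9-BBN 19 (not isolated)
Conditions: 9-BBN-H, THF, 0 °C → rt; then 8, Pd(OAc)2 (5 mol%), PCy3 (10 mol%), K3PO4·H2O, THF, rt → 40 °C
Reagents that add atoms: none
Why: Anti-Markovnikov hydroboration of the only terminal alkene followed by Suzuki–Miyaura alkyl–alkyl coupling with a primary bromide under Fu-type Pd/PCy3 conditions forms C13–C14 without touching a stereocentre.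

Step 12
Reactants: 20 silylated diyne
Product: 21 tert-butyl{[(3R,4R,8R)-4-methoxy-8-methylundeca-1,9-diyn-3-yl]oxy}dimethylsilane
Conditions: K2CO3 (0.2 equiv), MeOH, rt
Reagents that add atoms: none
Why: Protiodesilylation of the alkynylsilane as in step 8.

Step 13
Reactants: 21 diyne
Product: 23 tert-butyl{[(1E,3R,4R,8R)-1-iodo-4-methoxy-8-methylundec-1-en-9-yn-3-yl]oxy}dimethylsilane (fragment B), via alkenylzirconocene chloride 22 (not isolated)
Conditions: Cp2Zr(H)Cl (1.05 equiv), THF, 0 °C → rt; I2, 0 °C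
Reagents that add atoms: iodine II
Why: Hydrozirconation–iodination is selective for the terminal over the internal alkyne and gives the (E)-vinyl iodide by syn addition and retentive iodinolysis.

Step 14
Reactants: 24 2-vinyloxirane (racemic); 25 methanol
Product: 26 (2S)-2-methoxybut-3-en-1-ol
Conditions: Pd2(dba)3·CHCl3 (1 mol%), (R,R)-DACH-naphthyl Trost ligand (3 mol%; the antipode that gives the 2S ether), Et3B (1 mol%), CH2Cl2, rt
Reagents that add atoms: none
Why: Trost dynamic kinetic asymmetric allylic etherification, in which the π-allyl palladium intermediates from both epoxide enantiomers interconvert and boron-bound methoxide is delivered to the branched terminus, setting the future C24.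

Step 15
Reactants: 26 (2S)-2-methoxybut-3-en-1-ol
Product: 27 (2S)-2-methoxybut-3-enal
Conditions: Dess–Martin periodinane, NaHCO3, CH2Cl2, 0 °C; used crude at once
Reagents that add atoms: none
Why: Dess–Martin oxidation under buffered conditions avoids epimerisation or conjugation of the β,γ-unsaturated α-methoxy aldehyde.

Step 16
Reactants: 27 (2S)-2-methoxybut-3-enal; 4 (P)-allenylstannane
Product: 28 (3S,4S,5R)-3-methoxy-5-methyloct-1-en-6-yn-4-ol
Conditions: MgBr2·OEt2 (2 equiv), CH2Cl2, −23 °C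
Reagents that add atoms: none
Why: Marshall SE2′ addition of the chiral allenylstannane to the magnesium-chelated α-methoxy aldehyde: anti-SE2′ transfers axial chirality to C22, the open transition state gives the syn methyl/hydroxyl relation and chelation gives the syn hydroxyl/methoxy relation (matched pair).

Step 17
Reactants: 28 homopropargylic alcohol
Product: 29 tert-butyl{[(3S,4S,5R)-3-methoxy-5-methyloct-1-en-6-yn-4-yl]oxy}dimethylsilane
Conditions: TBSOTf, 2,6-lutidine, CH2Cl2, −78 → 0 °C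
Reagents that add atoms: tert-butyldimethylsilyl triflate CC(C)(C)[Si](C)(C)OS(=O)(=O)C(F)(F)F
Why: Silylation of the hindered secondary alcohol (C23) with the reactive silyl triflate.

Step 18
Reactants: 29 silyl ether
Product: 31 (2R,3S,4R)-3-[(tert-butyldimethylsilyl)oxy]-2-methoxy-4-methylhept-5-ynal, via ozonide 30 (not isolated)
Conditions: O3, CH2Cl2, −78 °C (dye end point); PPh3, −78 °C → rt; used crude
Reagents that add atoms: ozone [O-][O+]=O
Why: Alkene ozonolysis with reductive work-up, the vinyl group reacting far faster than the internal alkyne.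

Step 19
Reactants: 9 allyl methyl ether; 32 butanal
Product: 34 (3S,4S)-3-methoxyhept-1-en-4-ol, via (Z)-γ-methoxyallyl-B(lIpc)2 33 (not isolated)
Conditions: 9, s-BuLi, THF, −78 °C; (+)-Ipc2BOMe; BF3·OEt2; 32, −78 °C; HOCH2CH2NH2, rt
Reagents that add atoms: none
Why: Brown (Z)-γ-methoxyallylboration with the antipodal reagent from (−)-α-pinene gives the syn adduct by Re-face attack, setting C32 and C33.

Step 20
Reactants: 34 (3S,4S)-3-methoxyhept-1-en-4-ol
Product: 35 triethyl{[(3S,4S)-3-methoxyhept-1-en-4-yl]oxy}silane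
Conditions: TESCl, imidazole, DMF, 0 °C
Reagents that add atoms: chlorotriethylsilane CC[Si](CC)(CC)Cl
Why: Silylation with a group that can later be removed in the presence of TBS ethers.

Step 21
Reactants: 35 TES ether; 36 methacrolein
Product: 37 (2E,4S,5S)-4-methoxy-2-methyl-5-[(triethylsilyl)oxy]oct-2-enal
Conditions: second-generation Hoveyda–Grubbs catalyst RuCl2(H2IMes)(=CH-C6H4-2-Oi-Pr) (10 mol%), 36 (10 equiv), CH2Cl2, 40 °C
Reagents that add atoms: none
Why: Olefin cross-metathesis with a 1,1-disubstituted enal (ethylene is lost) gives the (E)-trisubstituted enal, the geometry needed for C30=C31.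

Step 22
Reactants: 38 propargyl bromide
Product: 41 5,5-dimethyl-2-(propa-1,2-dien-1-yl)-1,3,2-dioxaborinane, via allenylmagnesium bromide 39 (not isolated), via allenylboronic acid 40 (not isolated)
Conditions: Mg, HgCl2 (cat.), Et2O, 0 °C; B(OMe)3, −78 °C; 1 M HCl; 2,2-dimethylpropane-1,3-diol, MgSO4, Et2O, rt
Reagents that add atoms: trimethyl borate COB(OC)OC; 2,2-dimethylpropane-1,3-diol CC(C)(CO)CO
Why: Grignard formation with propargyl-to-allenyl transposition, borylation and diol esterification give the allenylboronate needed for the double allylboration.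

Step 23
Reactants: 41 allenylboronate; 31 aldehyde (C20–C25); 37 enal (C29–C36)
Product: 44 C20–C36 25,29-diol (23-OTBS 33-OTES), via γ-borylallylborane 42 (not isolated), via borinate-boronate adduct 43 (not isolated)
Conditions: (dIpc)2BH [from (+)-α-pinene], Et2O, −25 → 0 °C; 31, −78 °C, 2 h; 37, −78 °C → rt, 24 h; NaHCO3, H2O2, 0 °C
Reagents that add atoms: none
Why: Roush double allylboration: the Ipc2B-allyl end adds to the Si face of 31 (C25, anti to C24-OMe, matched with the Felkin preference), and the resulting α-substituted allylboronate adds to 37 through a chair with the substituent equatorial, giving the E C26=C27 olefin and the 1,5-anti C29 carbinol by 1,3-chirality transfer.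

Step 24
Reactants: 44 25,29-diol
Product: 45 C20–C36 alkyne with free C25-OH (23,29-bis-OTBS 33-OTES)
Conditions: TBSCl (1.1 equiv), imidazole, DMF, −20 → 0 °C
Reagents that add atoms: tert-butyldimethylsilyl chloride CC(C)(C)[Si](C)(C)Cl
Why: Site-selective silylation of the less hindered C29 hydroxyl (CH2 and isopropenyl-type neighbours) over the C25 hydroxyl, which is flanked by the branched CH(OMe)–CH(OTBS) unit and hydrogen-bonded to the C24 methoxy group.

Step 25
Reactants: 45 alkyne (C20–C36); 23 fragment B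
Product: 48 C10–C36 dienyne, via C20 alkenylzirconocene 46 (not isolated), via C20 alkenylzinc chloride 47 (not isolated)
Conditions: Cp2Zr(H)Cl (2.2 equiv), THF, rt → 40 °C; ZnCl2 (THF); Pd(PPh3)4 (5 mol%), 23 (1.1 equiv), rt
Reagents that add atoms: none
Why: Regioselective syn hydrozirconation of the methyl alkyne (Zr at the methyl-bearing C20, the first equivalent being consumed by the C25 hydroxyl) and Negishi coupling with retention at both partners give the (18E,20E)-diene.

Step 26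
Reactants: 48 dienyne (C10–C36); 18 fragment A
Product: 51 methyl ester of the C1–C36 seco acid, via C10 alkenylzirconocene 49 (not isolated), via C10 alkenylzinc chloride 50 (not isolated)
Conditions: Cp2Zr(H)Cl (2.2 equiv), THF, rt → 40 °C; ZnCl2 (THF); Pd(PPh3)4 (5 mol%), 18 (1.2 equiv), rt
Reagents that add atoms: none
Why: A second hydrozirconation/Negishi coupling (Zr at C10) builds the (8E,10E)-diene, the alkenylzinc tolerating the dienoate ester.

Step 27
Reactants: 51 seco ester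
Product: 52 seco acid (free C25-OH)
Conditions: LiOH·H2O, THF/MeOH/H2O 3:1:1, 0 °C → rt; aqueous KHSO4 to pH 4
Reagents that add atoms: lithium hydroxide [Li+].[OH-]
Why: Saponification of the methyl dienoate, to which the silyl ethers and the non-epimerisable stereocentres are stable.

Step 28
Reactants: 52 seco acid
Product: 54 26-membered macrolactone (7,17,23,29-tetra-OTBS 33-OTES), via mixed anhydride 53 (not isolated)
Conditions: 2-methyl-6-nitrobenzoic anhydride (MNBA, 1.5 equiv), DMAP (6 equiv), toluene, rt, slow addition to 1 mM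
Reagents that add atoms: none
Why: Shiina macrolactonization: the acylpyridinium formed from the mixed anhydride is trapped by the only free hydroxyl, C25-OH, with retention at C25, which is the ring closure of the biosynthesis.

Step 29
Reactants: 54 macrolactone
Product: 55 macrolactone with free C33-OH (tetra-OTBS)
Conditions: PPTS (0.3 equiv), MeOH/CH2Cl2 1:4, 0 °C
Reagents that add atoms: none
Why: Mild acid methanolysis cleaves the secondary TES ether selectively in the presence of the four TBS ethers.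

Step 30
Reactants: 55 macrolactone with free C33-OH
Product: 56 30,31-epoxy macrolactone (tetra-OTBS)
Conditions: VO(acac)2 (20 mol%), t-BuOOH (2 equiv, in decane), CH2Cl2, 0 °C → rt
Reagents that add atoms: tert-butyl hydroperoxide CC(C)(C)OO
Why: Hydroxyl-directed vanadium-catalysed epoxidation of the homoallylic alcohol: allylic 1,3-strain from the C30 methyl holds C32–H in the olefin plane, so the vanadate on C33-O delivers oxygen to the face away from the C32 methoxy group (giving the C30/C31 configuration of the target), and olefins without a bound alkoxide are not oxidised.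

Step 31
Reactants: 56 epoxy macrolactone
Product: 57 CNP0253553.3
Conditions: HF·pyridine, excess pyridine, THF, 0 °C → rt
Reagents that add atoms: none
Why: Buffered fluoride-mediated global desilylation removes the four TBS ethers without base (no Payne rearrangement, no C25→C23 acyl shift) and without strong acid (epoxide kept).

**Compound list**
1 | pent-3-yn-2-one | CC#CC(C)=O | starting material
2 | (R)-pent-3-yn-2-ol | C[C@@H](O)C#CC | intermediate
3 | (R)-pent-3-yn-2-yl methanesulfonate | C[C@@H](OS(C)(=O)=O)C#CC | intermediate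
4 | (P)-tributyl(penta-2,3-dien-2-yl)stannane | [H]C(C)=[C@]=C(C)[Sn](CCCC)(CCCC)CCCC | intermediate
5 | formaldehyde | C=O | starting material
6 | (P)-(penta-2,3-dien-2-yl)indium iodide methanesulfonate | [H]C(C)=[C@]=C(C)[In](I)OS(C)(=O)=O | intermediate (not isolated)
7 | (S)-2-methylpent-3-yn-1-ol | C[C@H](CO)C#CC | intermediate
8 | (S)-1-bromo-2-methylpent-3-yne | C[C@H](CBr)C#CC | intermediate
9 | allyl methyl ether | C=CCOC | starting material
10 | 3-(trimethylsilyl)prop-2-ynal | C[Si](C)(C)C#CC=O | starting material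
11 | (Z)-(3-methoxyprop-2-en-1-yl)diisopinocampheylborane, Ipc from (+)-α-pinene | CO/C=C\CB([C@@H]1C[C@@H]2C[C@H]([C@H]1C)C2(C)C)[C@@H]1C[C@@H]2C[C@H]([C@H]1C)C2(C)C | intermediate (not isolated)
12 | (3R,4R)-4-methoxy-1-(trimethylsilyl)hex-5-en-1-yn-3-ol | C=C[C@@H](OC)[C@H](O)C#C[Si](C)(C)C | intermediate
13 | tert-butyl{[(3R,4R)-4-methoxy-1-(trimethylsilyl)hex-5-en-1-yn-3-yl]oxy}dimethylsilane | C=C[C@@H](OC)[C@H](O[Si](C)(C)C(C)(C)C)C#C[Si](C)(C)C | intermediate
14 | tert-butyl{[(3R,4R)-4-methoxyhex-5-en-1-yn-3-yl]oxy}dimethylsilane | C=C[C@@H](OC)[C@H](O[Si](C)(C)C(C)(C)C)C#C | intermediate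
15 | (E)-alkenylzirconocene chloride from 14 (Zr at the alkyne terminus) | C=C[C@@H](OC)[C@H](O[Si](C)(C)C(C)(C)C)/C=C/[Zr](Cl)(C1C=CC=C1)C1C=CC=C1 | intermediate (not isolated)
16 | tert-butyl{[(1E,3R,4R)-1-iodo-4-methoxyhexa-1,5-dien-3-yl]oxy}dimethylsilane | C=C[C@@H](OC)[C@H](O[Si](C)(C)C(C)(C)C)/C=C/I | intermediate
17 | methyl (2E,4E)-hexa-2,4-dienoate (methyl sorbate) | C/C=C/C=C/C(=O)OC | starting material
18 | fragment A (C1–C9): methyl (2E,4E,6R,7R,8E)-7-[(tert-butyldimethylsilyl)oxy]-9-iodo-6-methoxynona-2,4,8-trienoate | COC(=O)/C=C/C=C/[C@@H](OC)[C@H](O[Si](C)(C)C(C)(C)C)/C=C/I | intermediate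
19 | B-alkyl-9-BBN from 13 (boron on the former terminal CH2, C14) | C1CC2CCCC(C1)B2CC[C@@H](OC)[C@H](O[Si](C)(C)C(C)(C)C)C#C[Si](C)(C)C | intermediate (not isolated)
20 | tert-butyl{[(3R,4R,8R)-4-methoxy-8-methyl-1-(trimethylsilyl)undeca-1,9-diyn-3-yl]oxy}dimethylsilane | CC#C[C@H](C)CCC[C@@H](OC)[C@H](O[Si](C)(C)C(C)(C)C)C#C[Si](C)(C)C | intermediate
21 | tert-butyl{[(3R,4R,8R)-4-methoxy-8-methylundeca-1,9-diyn-3-yl]oxy}dimethylsilane | CC#C[C@H](C)CCC[C@@H](OC)[C@H](O[Si](C)(C)C(C)(C)C)C#C | intermediate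
22 | (E)-alkenylzirconocene chloride from 21 (Zr at C19) | CC#C[C@H](C)CCC[C@@H](OC)[C@H](O[Si](C)(C)C(C)(C)C)/C=C/[Zr](Cl)(C1C=CC=C1)C1C=CC=C1 | intermediate (not isolated)
23 | fragment B (C10–C19): tert-butyl{[(1E,3R,4R,8R)-1-iodo-4-methoxy-8-methylundec-1-en-9-yn-3-yl]oxy}dimethylsilane | CC#C[C@H](C)CCC[C@@H](OC)[C@H](O[Si](C)(C)C(C)(C)C)/C=C/I | intermediate
24 | 2-vinyloxirane (racemic) | C=CC1CO1 | starting material
25 | methanol | CO | starting material
26 | (2S)-2-methoxybut-3-en-1-ol | OC[C@H](C=C)OC | intermediate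
27 | (2S)-2-methoxybut-3-enal | O=C[C@H](C=C)OC | intermediate
28 | (3S,4S,5R)-3-methoxy-5-methyloct-1-en-6-yn-4-ol | CC#C[C@@H](C)[C@H](O)[C@H](C=C)OC | intermediate
29 | tert-butyl{[(3S,4S,5R)-3-methoxy-5-methyloct-1-en-6-yn-4-yl]oxy}dimethylsilane | CC#C[C@@H](C)[C@H](O[Si](C)(C)C(C)(C)C)[C@H](C=C)OC | intermediate
30 | ozonide (1,2,4-trioxolane) of 29 | CC#C[C@@H](C)[C@H](O[Si](C)(C)C(C)(C)C)[C@H](C1OCOO1)OC | intermediate (not isolated)
31 | (2R,3S,4R)-3-[(tert-butyldimethylsilyl)oxy]-2-methoxy-4-methylhept-5-ynal (C20–C25) | CC#C[C@@H](C)[C@H](O[Si](C)(C)C(C)(C)C)[C@H](C=O)OC | intermediate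
32 | butanal | CCCC=O | starting material
33 | (Z)-(3-methoxyprop-2-en-1-yl)diisopinocampheylborane, Ipc from (−)-α-pinene | CO/C=C\CB([C@H]1C[C@H]2C[C@@H]([C@@H]1C)C2(C)C)[C@H]1C[C@H]2C[C@@H]([C@@H]1C)C2(C)C | intermediate (not isolated)
34 | (3S,4S)-3-methoxyhept-1-en-4-ol | CCC[C@H](O)[C@@H](OC)C=C | intermediate
35 | triethyl{[(3S,4S)-3-methoxyhept-1-en-4-yl]oxy}silane | CCC[C@H](O[Si](CC)(CC)CC)[C@@H](OC)C=C | intermediate
36 | methacrolein | CC(=C)C=O | starting material
37 | (2E,4S,5S)-4-methoxy-2-methyl-5-[(triethylsilyl)oxy]oct-2-enal (C29–C36) | CCC[C@H](O[Si](CC)(CC)CC)[C@@H](OC)/C=C(\C)C=O | intermediate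
38 | propargyl bromide | C#CCBr | starting material
39 | allenylmagnesium bromide | C=C=C[Mg]Br | intermediate (not isolated)
40 | propa-1,2-dien-1-ylboronic acid | C=C=CB(O)O | intermediate (not isolated)
41 | 5,5-dimethyl-2-(propa-1,2-dien-1-yl)-1,3,2-dioxaborinane | C=C=CB1OCC(C)(C)CO1 | intermediate
42 | (E)-[3-(5,5-dimethyl-1,3,2-dioxaborinan-2-yl)prop-2-en-1-yl]diisopinocampheylborane, Ipc from (+)-α-pinene | CC1(C)COB(/C=C/CB([C@@H]2C[C@@H]3C[C@H]([C@H]2C)C3(C)C)[C@@H]2C[C@@H]3C[C@H]([C@H]2C)C3(C)C)OC1 | intermediate (not isolated)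
43 | adduct of 42 and 31: C25 O-diisopinocampheylborinate, C26 dioxaborinanyl, terminal vinyl (25,26-anti) | CC#C[C@@H](C)[C@H](O[Si](C)(C)C(C)(C)C)[C@@H](OC)[C@@H](OB([C@@H]1C[C@@H]2C[C@H]([C@H]1C)C2(C)C)[C@@H]1C[C@@H]2C[C@H]([C@H]1C)C2(C)C)[C@H](C=C)B1OCC(C)(C)CO1 | intermediate (not isolated)
44 | C20–C36 25,29-diol: 20-yne, (26E,30E)-diene, 23-OTBS, 33-OTES, 24- and 32-OMe, stereocentres as in 57 | CCC[C@H](O[Si](CC)(CC)CC)[C@@H](OC)/C=C(\C)/[C@@H](O)C/C=C/[C@H](O)[C@H](OC)[C@@H](O[Si](C)(C)C(C)(C)C)[C@H](C)C#CC | intermediate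
45 | 44 with C29-OTBS, C25-OH free | CCC[C@H](O[Si](CC)(CC)CC)[C@@H](OC)/C=C(\C)/[C@@H](O[Si](C)(C)C(C)(C)C)C/C=C/[C@H](O)[C@H](OC)[C@@H](O[Si](C)(C)C(C)(C)C)[C@H](C)C#CC | intermediate
46 | C20 alkenylzirconocene chloride of 45 (C25 zirconium alkoxide) | CCC[C@H](O[Si](CC)(CC)CC)[C@@H](OC)/C=C(\C)/[C@@H](O[Si](C)(C)C(C)(C)C)C/C=C/[C@H](O[Zr](Cl)(C1C=CC=C1)C1C=CC=C1)[C@H](OC)[C@@H](O[Si](C)(C)C(C)(C)C)[C@H](C)/C=C(\C)[Zr](Cl)(C1C=CC=C1)C1C=CC=C1 | intermediate (not isolated)
47 | C20 alkenylzinc chloride from 46 | CCC[C@H](O[Si](CC)(CC)CC)[C@@H](OC)/C=C(\C)/[C@@H](O[Si](C)(C)C(C)(C)C)C/C=C/[C@H](O[Zr](Cl)(C1C=CC=C1)C1C=CC=C1)[C@H](OC)[C@@H](O[Si](C)(C)C(C)(C)C)[C@H](C)/C=C(\C)[Zn]Cl | intermediate (not isolated)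
48 | C10–C36 dienyne: 10-yne, (18E,20E,26E,30E)-tetraene, 17,23,29-tris-OTBS, 33-OTES, 25-OH | CCC[C@H](O[Si](CC)(CC)CC)[C@@H](OC)/C=C(\C)/[C@@H](O[Si](C)(C)C(C)(C)C)C/C=C/[C@H](O)[C@H](OC)[C@@H](O[Si](C)(C)C(C)(C)C)[C@H](C)/C=C(\C)/C=C/[C@@H](O[Si](C)(C)C(C)(C)C)[C@H](OC)CCC[C@@H](C)C#CC | intermediate
49 | C10 alkenylzirconocene chloride of 48 (C25 zirconium alkoxide) | CCC[C@H](O[Si](CC)(CC)CC)[C@@H](OC)/C=C(\C)/[C@@H](O[Si](C)(C)C(C)(C)C)C/C=C/[C@H](O[Zr](Cl)(C1C=CC=C1)C1C=CC=C1)[C@H](OC)[C@@H](O[Si](C)(C)C(C)(C)C)[C@H](C)/C=C(\C)/C=C/[C@@H](O[Si](C)(C)C(C)(C)C)[C@H](OC)CCC[C@@H](C)/C=C(\C)[Zr](Cl)(C1C=CC=C1)C1C=CC=C1 | intermediate (not isolated)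
50 | C10 alkenylzinc chloride from 49 | CCC[C@H](O[Si](CC)(CC)CC)[C@@H](OC)/C=C(\C)/[C@@H](O[Si](C)(C)C(C)(C)C)C/C=C/[C@H](O[Zr](Cl)(C1C=CC=C1)C1C=CC=C1)[C@H](OC)[C@@H](O[Si](C)(C)C(C)(C)C)[C@H](C)/C=C(\C)/C=C/[C@@H](O[Si](C)(C)C(C)(C)C)[C@H](OC)CCC[C@@H](C)/C=C(\C)[Zn]Cl | intermediate (not isolated)
51 | methyl ester of the C1–C36 seco acid: 7,17,23,29-tetra-OTBS, 33-OTES, 25-OH | CCC[C@H](O[Si](CC)(CC)CC)[C@@H](OC)/C=C(\C)/[C@@H](O[Si](C)(C)C(C)(C)C)C/C=C/[C@H](O)[C@H](OC)[C@@H](O[Si](C)(C)C(C)(C)C)[C@H](C)/C=C(\C)/C=C/[C@@H](O[Si](C)(C)C(C)(C)C)[C@H](OC)CCC[C@@H](C)/C=C(\C)/C=C/[C@@H](O[Si](C)(C)C(C)(C)C)[C@H](OC)/C=C/C=C/C(=O)OC | intermediate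
52 | C1–C36 seco acid (25-OH free) | CCC[C@H](O[Si](CC)(CC)CC)[C@@H](OC)/C=C(\C)/[C@@H](O[Si](C)(C)C(C)(C)C)C/C=C/[C@H](O)[C@H](OC)[C@@H](O[Si](C)(C)C(C)(C)C)[C@H](C)/C=C(\C)/C=C/[C@@H](O[Si](C)(C)C(C)(C)C)[C@H](OC)CCC[C@@H](C)/C=C(\C)/C=C/[C@@H](O[Si](C)(C)C(C)(C)C)[C@H](OC)/C=C/C=C/C(=O)O | intermediate
53 | mixed anhydride of 52 with 2-methyl-6-nitrobenzoic acid | CCC[C@H](O[Si](CC)(CC)CC)[C@@H](OC)/C=C(\C)/[C@@H](O[Si](C)(C)C(C)(C)C)C/C=C/[C@H](O)[C@H](OC)[C@@H](O[Si](C)(C)C(C)(C)C)[C@H](C)/C=C(\C)/C=C/[C@@H](O[Si](C)(C)C(C)(C)C)[C@H](OC)CCC[C@@H](C)/C=C(\C)/C=C/[C@@H](O[Si](C)(C)C(C)(C)C)[C@H](OC)/C=C/C=C/C(=O)OC(=O)c1c(C)cccc1[N+](=O)[O-] | intermediate (not isolated)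
54 | 26-membered macrolactone, 30,31-alkene (E), 7,17,23,29-tetra-OTBS, 33-OTES | CCC[C@H](O[Si](CC)(CC)CC)[C@@H](OC)/C=C(\C)/[C@@H](O[Si](C)(C)C(C)(C)C)C/C=C/[C@@H]1OC(=O)/C=C/C=C/[C@@H](OC)[C@H](O[Si](C)(C)C(C)(C)C)/C=C/C(C)=C/[C@H](C)CCC[C@@H](OC)[C@H](O[Si](C)(C)C(C)(C)C)/C=C/C(C)=C/[C@@H](C)[C@H](O[Si](C)(C)C(C)(C)C)[C@H]1OC | intermediate
55 | 54 with C33-OH free | CCC[C@H](O)[C@@H](OC)/C=C(\C)/[C@@H](O[Si](C)(C)C(C)(C)C)C/C=C/[C@@H]1OC(=O)/C=C/C=C/[C@@H](OC)[C@H](O[Si](C)(C)C(C)(C)C)/C=C/C(C)=C/[C@H](C)CCC[C@@H](OC)[C@H](O[Si](C)(C)C(C)(C)C)/C=C/C(C)=C/[C@@H](C)[C@H](O[Si](C)(C)C(C)(C)C)[C@H]1OC | intermediate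
56 | 30,31-epoxide of 55 (epoxide configured as in 57), 7,17,23,29-tetra-OTBS | CCC[C@H](O)[C@@H](OC)[C@H]1O[C@]1(C)[C@@H](O[Si](C)(C)C(C)(C)C)C/C=C/[C@@H]1OC(=O)/C=C/C=C/[C@@H](OC)[C@H](O[Si](C)(C)C(C)(C)C)/C=C/C(C)=C/[C@H](C)CCC[C@@H](OC)[C@H](O[Si](C)(C)C(C)(C)C)/C=C/C(C)=C/[C@@H](C)[C@H](O[Si](C)(C)C(C)(C)C)[C@H]1OC | intermediate
57 | CNP0253553.3 (6R,7R,12R,16R,17R,22R,23S,24R,25S,29S,30R,31R,32R,33S) | CCC[C@H](O)[C@@H](OC)[C@H]1O[C@]1(C)[C@@H](O)C/C=C/[C@@H]1OC(=O)/C=C/C=C/[C@@H](OC)[C@H](O)/C=C/C(C)=C/[C@H](C)CCC[C@@H](OC)[C@H](O)/C=C/C(C)=C/[C@@H](C)[C@H](O)[C@H]1OC | target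

**Totals and risks**
Total step count: 31. Longest linear sequence: 15 steps (1, 2, 3, 16, 17, 18, 23, 24, 25, 26, 27, 28, 29, 30, 31).

Three steps most likely to fail:

Step 11 (alkyl–alkyl Suzuki coupling). The bromide 8 is β-branched, so oxidative addition is slow and β-hydride elimination may compete. Fallback, setting out from 13 and coming back at 20: 13 is hydroborated to 19 as before, and 19 is oxidised with NaBO3·4H2O to the primary alcohol (3R,4R)-4-[(tert-butyldimethylsilyl)oxy]-3-methoxy-6-(trimethylsilyl)hex-5-yn-1-ol F1. TsCl/pyridine turns it into the tosylate F2. Bromide 8 is converted with Mg in THF into (S)-(2-methylpent-3-yn-1-yl)magnesium bromide F3, which displaces the unbranched tosylate of F2 under Li2CuCl4 catalysis (THF, −30 → 0 °C) to give 20. The polarity is reversed, so the branched partner is now the nucleophile.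

Step 24 (site-selective silylation of the 25,29-diol). Selectivity rests only on the steric difference between the two allylic carbinols. Fallback, setting out from 37 and coming back at 45 (44 is bypassed): enal 37 is propargylated with allenylboronic acid pinacol ester and the TRIP phosphoric acid antipode matched to the 29S carbinol, giving the homopropargylic alcohol F4. TBSOTf/2,6-lutidine gives the silyl ether F5. Cp2Zr(H)Cl gives the alkenylzirconocene F6 and I2 the (E)-vinyl iodide F7. CrCl2/NiCl2 (cat.) in DMSO converts F7 into the alkenylchromium dichloride F8, which adds to aldehyde 31 (Nozaki–Hiyama–Kishi, Felkin-controlled, 24,25-anti) to give 45, with C29 already protected and C25-OH free.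

Step 30 (late directed epoxidation). The homoallylic trisubstituted alkene may react slowly, or the substrate-derived facial bias may be incomplete on the full macrolide. Fallback, setting out from 55 and coming back at 56: stereocontrol is moved from the substrate to a chiral catalyst by using Hf(Ot-Bu)4 with a C2-symmetric chiral bishydroxamic acid ligand and cumene hydroperoxide (toluene, 0 °C), a Yamamoto-type system built for homoallylic alcohols, with the ligand antipode that reinforces the substrate preference; no new isolated compound is made.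

**Further compounds**
F1 | step 11 | (3R,4R)-4-[(tert-butyldimethylsilyl)oxy]-3-methoxy-6-(trimethylsilyl)hex-5-yn-1-ol | OCC[C@@H](OC)[C@H](O[Si](C)(C)C(C)(C)C)C#C[Si](C)(C)C
F2 | step 11 | 4-methylbenzenesulfonate of F1 | Cc1ccc(cc1)S(=O)(=O)OCC[C@@H](OC)[C@H](O[Si](C)(C)C(C)(C)C)C#C[Si](C)(C)C
F3 | step 11 | (S)-(2-methylpent-3-yn-1-yl)magnesium bromide | C[C@H](C[Mg]Br)C#CC
F4 | step 24 | C26–C36 homopropargylic alcohol: (4S,5E,7S,8S)-7-methoxy-5-methyl-8-[(triethylsilyl)oxy]undec-5-en-1-yn-4-ol | CCC[C@H](O[Si](CC)(CC)CC)[C@@H](OC)/C=C(\C)/[C@@H](O)CC#C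
F5 | step 24 | tert-butyldimethylsilyl ether of F4 | CCC[C@H](O[Si](CC)(CC)CC)[C@@H](OC)/C=C(\C)/[C@@H](O[Si](C)(C)C(C)(C)C)CC#C
F6 | step 24 | (E)-alkenylzirconocene chloride from F5 (Zr at C26) | CCC[C@H](O[Si](CC)(CC)CC)[C@@H](OC)/C=C(\C)/[C@@H](O[Si](C)(C)C(C)(C)C)C/C=C/[Zr](Cl)(C1C=CC=C1)C1C=CC=C1
F7 | step 24 | (E)-vinyl iodide from F6 (I at C26) | CCC[C@H](O[Si](CC)(CC)CC)[C@@H](OC)/C=C(\C)/[C@@H](O[Si](C)(C)C(C)(C)C)C/C=C/I
F8 | step 24 | (E)-alkenylchromium dichloride from F7 | CCC[C@H](O[Si](CC)(CC)CC)[C@@H](OC)/C=C(\C)/[C@@H](O[Si](C)(C)C(C)(C)C)C/C=C/[Cr](Cl)Cl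
F0 | step 30 | none | none
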